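In minutes first, then in powers of ten, I ask how many times one exchange fits into the run.

| flask | substrate | remark | time |
|---|---|---|---|
| alpha | 0.20 mM | one stirred flow tank at steady state, fed with the mixture as stated, mean residence time 3.0 min |  |
| gamma | 0.20 mM | plug flow through a tube for 3.0 min, no back-mixing | 3.0 min |
| beta | 0.20 mM | everything together in a closed stirred flask, run for 3.0 min | 3.0 min |

1. the set-up with the highest amount of target at the outlet or at the end, in percent of the substrate put in ("none" if the first two lie within 2 percentage points) (alpha / gamma / beta / none)
2. amount of target at the outlet or at the end, in percent of the substrate put in, alpha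
3. amount of target at the outlet or at the end, in percent of the substrate put in, gamma
4. amount of target at the outlet or at the end, in percent of the substrate put in, beta

- percent here means substrate units held: one self-condensation product counts as two
- a doubled species enters its step squared and goes two at a time
- the stated concentrations are those of everything mixed, before any reaction; amounts are the same in each set-up
- run time (gamma): 3.0 min

    substrate ⇌ target (K1 = 1.8, k1 = 0.031 s⁻¹)
    substrate ⇌ isomer of the product A (K2 = 2.6, k2 = 0.0048 s⁻¹)
    target ⇌ isomer of the product A (k3 = 0.053 s⁻¹)
    2 substrate → self-condensation product (k4 = 0.33 L mol⁻¹ s⁻¹)
    target ⇌ isomer of the product B (K5 = 1.1, k5 = 0.012 s⁻¹)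

I want two times for this reckoning, and I choose them by elimination. The self-condensation has a first half-life of 126 min at the full charge, 1.62 powers of ten longer than the run of 3.0 min, so I set it aside. The direct step from substrate to isomer of the product A has k2 = 0.0048 s⁻¹, slower than the route through target, whose steps have k1 = 0.031 s⁻¹ and k3 = 0.053 s⁻¹, so I set that aside too. Substrate exchanges with target in 0.346 min. Target exchanges with isomer of the product B in τ = 1/(k5 + k5/K5) = 0.728 min, which is longer, so τ is my clock.

The exchange count N, the run time divided by τ, is 4.12, or 0.615 as a power of ten. With that count I expect target near its share at rest with the self-condensation set aside, K1/(1 + K1 + K2 + K1·K5) = 24.4%, in all three set-ups. I can't reckon by hand how far the stirred tank lags, but I commit to no winner.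

The forecast gives 24.6% for alpha, 25% for gamma, 25% for beta, and none as best, its figures for target standing a little above my share. It holds that “Plug flow and the closed flask are the same kinetically”.

The simulation gives 24.6%, 25.0% and 25.0%, and none as best.

In beta, the closed flask, after N = 4.12, substrate stood at 14.2% and isomer of the product A at 36.6% while step 5 had brought isomer of the product B to 24.0%, whereas in alpha, the tank, the same N, reckoned on the mean residence time, left substrate at 25.1% and isomer of the product B at 17.9%. In gamma, the tube, left ten times as long, for 30.0 min, N reached 41.2 and target stood at 24.2%.

(Its constants were drawn at random within sensible limits.)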